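## The problem

The target **29** is a sesquineolignan made of three guaiacyl units. Ring A sits on C2 of a 2,3-dihydrobenzofuran (O1–C2–C3–C3a–C7a) whose benzo ring is ring B, with OMe on C7 and a hydroxymethyl arm (C9) on C3. C5 of ring B carries the chain C7'H(OH)–C8'H(C9'H2OH)–ring C. There are four stereocentres in two pairs: C2 (S) and C3 (R), trans on the dihydrofuran, and C7' (S) and C8' (R), which stand in a syn aldol relationship along C9'–C8'–C7'–ring B. Within a pair one centre can set the other: ring closure ties C3 to C2, and a closed aldol transition state ties C7' to C8'. The pairs are insulated from each other by ring B, so each needs its own source of absolute configuration. The molecule tolerates little rough treatment. A ring A phenoxide can expel O1 from C2 as a para-quinone methide. The C7' carbinol is para to O1, ionises under acid and can fragment with loss of C9'. The 1,3-diol can undergo retro-aldol-type cleavage under strong base. The last operations must therefore be close to neutral, and all masking groups should leave together. The enabling feature is the atom set O1–C7a–C3a–C3, which is an ortho-quinone methide of ring B (C7a=O, C3a=C3) with electrophilic C3 and nucleophilic O1. The remaining ring atom C2 carries ring A and must act first as a nucleophile and then as an electrophile, which is the behaviour of a sulfonium ylide carbon.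

## Retrosynthesis

**Protecting groups (29 ⇒ 28).** No skeletal bond is cut. The two phenols are carried as triisopropylsilyl ethers and the C9 hydroxyl as a tert-butyldimethylsilyl ether, so that **28** is unmasked in one buffered fluoride treatment. Benzyl ethers were rejected because hydrogenolysis endangers the benzylic C2–O1 and C7'–OH bonds, and acetals because their removal needs acid.

**C7'–C8' (28 ⇒ 27 ⇒ 19 + 25).** The chain is cut between the carbinol carbon and the carbon bearing ring C. An Evans syn aldol of aldehyde **19** with the boron enolate of arylacetyl imide **25** sets both chain centres by reagent control. This is required because the C2/C3 pair is too remote to direct them. The neighbouring cut, a ring B aryl metal adding to an α-aryl aldehyde, was rejected because that aldehyde is configurationally labile and only one centre would be under control. Reductive removal of the auxiliary from **27** delivers C9'H2OH directly. The forward reaction must give the (2S,3S) syn adduct; the (S)-benzyloxazolidinone **23** provides this sense. The cut removes ring C and two stereocentres and leaves an aldehyde that contains only the phenylcoumaran.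

**C5–CHO (19 ⇒ 17).** The formyl carbon is traced back to a bromine atom on C5. A free aldehyde would itself be attacked by the ylide of the key step, whereas the bromide is inert to carbonate and is converted cleanly by halogen–lithium exchange and formylation.

**C2–C3 and O1–C2 (17 ⇒ 5 + 13).** Both bonds to C2 are cut at once. This leaves an ortho-quinone methide of ring B, stored as the bench-stable 2-(1-sulfonylalkyl)phenol **5**, and a benzylic sulfonium salt **13** that holds C2, ring A and a C2-symmetric chiral thiolane. Cutting only O1–C2 or only C3–C3a gives linear precursors in which the two centres have to be built beforehand. The double cut gives two guaiacol-derived halves of similar size and forms ring, two bonds and two stereocentres in one step. The forward reaction must favour trans closure and one ylide face, and must outrun tautomerisation of the alkyl-substituted quinone methide. The sulfone is preferred as leaving group because carbonate alone releases it; halide or acetate precursors that need fluoride would not spare the silyl ethers.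

**Sulfone 5 (5 ⇒ 4 ⇒ 1 + 2).** The C–S bond is cut to the ortho-hydroxybenzylic alcohol **4**, which exchanges OH for an arenesulfinyl sulfur under weak acid. The C3–C3a bond of **4** is cut to 4-bromo-2-methoxyphenol **1** and silyloxyacetaldehyde **2**. A one-pot condensation of phenol, aldehyde and sulfinic acid was rejected: the bromophenol is a weak nucleophile and also offers the position para to its methoxy group. Magnesium phenoxide chelation directs the aldehyde to the single free ortho position instead.

**Sulfonium salt 13 (13 ⇒ 12 + 8; 12 ⇒ 11 ⇒ 10 ⇒ 9; 8 ⇒ 7 ⇒ 6).** The S–CH2 bond is cut to benzylic bromide **12** and (2S,5S)-2,5-dimethylthiolane **8**. Bromide **12** comes from vanillin **9** by silylation (**10**), reduction (**11**) and bromination. Thiolane **8** comes from (2R,5R)-hexane-2,5-diol **6** through dimesylate **7** with inversion at both carbons.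

**Imide 25 (25 ⇒ 22 + 23; 22 ⇒ 20).** The N-acyl bond is cut to the silylated arylacetic acid **22**, obtained from homovanillic acid **20**, and oxazolidinone **23**.

## Roads not taken

Alternative 1: The cut is C3–C3a. An aryllithium generated by halogen–lithium exchange at C3a of the bromoaryl ether epoxide **A2** would attack the internal carbon of the terminal epoxide in a 5-exo closure and give the trans hydroxymethyl dihydrobenzofuran **A1** with C9–OH set free. Both centres would derive from one Sharpless asymmetric epoxidation and two stereospecific inversions, so the absolute configuration rests on firmer ground than in the chosen plan. The weak points lie in the preparation and the closure. The ether must be made by opening an electron-rich aryl glycidol at its benzylic carbon with a phenol hindered on both ortho positions, where partial ionisation erodes configuration. The organolithium closure must choose the internal over the terminal epoxide carbon (five- versus six-membered ring), and it must outrun base-induced epoxide isomerisation next to the acidic benzylic ether hydrogen. C5 has to travel as an acetal, which adds protection and an acidic unmasking, and the sequence is linear. Against the better stereochemical precedent of this road, the chosen plan offers convergence, a mild carbonate step in place of a cryogenic alkyllithium cyclisation, and a bromide at C5 that needs no protecting-group steps.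

Alternative 2: The cut is C2–C3. A chiral dirhodium tetracarboxylate of the N-phthaloyl amino acid class would convert aryldiazoacetate **A4** into a carbene at C3 that inserts into the benzylic C–H bond of the ring A benzyl ether. The first-formed cis ester **A5** would then be epimerised at C3 by an amidine base to the trans ester **A3**. **A3** is (2S,3S) by the sequence rule because the ester outranks C2; its spatial arrangement is that of **17**. Enantioselective insertion of this kind into electron-rich benzyl ethers is well established, and in this respect the road is stronger than the chosen plan. It would also use the same benzylic bromide **12** for the ether. Its drawbacks for this target are structural. The diazo ester requires a ring B arylacetate that is not a simple commercial compound, and the sequence to **A4** is linear. The epimerisation runs through an ester enolate that can expel the ring B phenoxide from C2, which would racemise C2 on reclosure. The ester is at the wrong oxidation level and is incompatible with the later aryllithium, so reduction and silylation must be added before C5 can be formylated. The chosen plan sets against the better-precedented induction a convergent assembly that delivers C3 already as the protected hydroxymethyl group and avoids any enolisable centre next to the ring oxygen.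

Alternative 3: The cut is O1–C2. A Lewis acid would ionise the benzylic carbinol of triol **A7**, and the ring B phenol would trap the ring A-stabilised cation to give the trans dihydrobenzofuran **A6**. The closure is stereoconvergent, so only the centre that becomes C3 has to be set and the carbinol configuration is irrelevant. This makes it the most forgiving of the four roads, and the ring closure itself is classical. Its cost is in the approach. **A7** needs a ring B arylacetic acid with a protected phenol, a first auxiliary-controlled aldol or alkylation, reduction and phenol deprotection, and then a second auxiliary sequence for the side chain. The Lewis acid must spare the aryl silyl ether, trans selectivity is thermodynamic rather than enforced, and **A6** must still be silylated before halogen–lithium exchange. The chosen plan is shorter and convergent and forms the C2–C3 bond as well as the O1–C2 bond in the ring-forming step. It carries the greater risk in absolute control, and that risk is addressed in the closing section.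

Key step: step 9

## Route

Assumption: the facial preference of the 2,5-dimethylthiolanium benzylide known from carbonyl addition is taken to carry over to conjugate addition, which predicts (2S)-C2 from the (2S,5S)-sulfide **8**; if the sense proves opposite, the enantiomeric diol is used in step 3 and nothing else changes.

Step 1
Reactants: 1 4-bromo-2-methoxyphenol; 2 (tert-butyldimethylsilyloxy)acetaldehyde
Product: 4 4-bromo-2-[2-(tert-butyldimethylsilyloxy)-1-hydroxyethyl]-6-methoxyphenol (racemic), via bromomagnesium phenoxide 3 (not isolated)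
Conditions: EtMgBr (1.0 equiv), Et2O, 0 °C; solvent exchanged for CH2Cl2; 2, 25 °C; aq. NH4Cl
Reagents that add atoms: none
Why: Ortho-specific hydroxyalkylation of a magnesium phenoxide: the aldehyde bound to magnesium is delivered through a six-membered chelate to the only free position ortho to the phenoxide oxygen, the para position being blocked by bromine. The carbinol centre is racemic, which is immaterial because it becomes trigonal in step 9.

Step 2
Reactants: 4 4-bromo-2-[2-(tert-butyldimethylsilyloxy)-1-hydroxyethyl]-6-methoxyphenol
Product: 5 4-bromo-2-[2-(tert-butyldimethylsilyloxy)-1-(4-methylphenylsulfonyl)ethyl]-6-methoxyphenol (racemic)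
Conditions: p-TolSO2H (2 equiv), CH2Cl2, 25 °C
Reagents that add atoms: p-toluenesulfinic acid, Cc1ccc(cc1)S(=O)O
Why: Acid-mediated SN1-type substitution of an ortho-hydroxybenzylic alcohol by the sulfur atom of the sulfinic acid, the standard entry to 2-(1-sulfonylalkyl)phenols. The ortho hydroxyl assists ionisation, and the primary silyl ether should tolerate the weak acid in an anhydrous medium.

Step 3
Reactants: 6 (2R,5R)-hexane-2,5-diol
Product: 7 (2R,5R)-hexane-2,5-diyl dimethanesulfonate
Conditions: MsCl, Et3N, CH2Cl2, −20 → 0 °C
Reagents that add atoms: methanesulfonyl chloride, CS(=O)(=O)Cl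
Why: O-Sulfonylation of both secondary alcohols; no bond to a stereocentre is broken, so the configuration is retained.

Step 4
Reactants: 7 (2R,5R)-hexane-2,5-diyl dimethanesulfonate
Product: 8 (2S,5S)-2,5-dimethylthiolane
Conditions: Na2S·9H2O, DMSO, 25 °C
Reagents that add atoms: sodium sulfide, [Na+].[Na+].[S-2]
Why: Double SN2 displacement by sulfide, first intermolecular and then 5-exo-tet. Each carbon is inverted once, so the (2R,5R)-dimesylate gives the trans, C2-symmetric (2S,5S)-thiolane.

Step 5
Reactants: 9 vanillin (4-hydroxy-3-methoxybenzaldehyde)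
Product: 10 3-methoxy-4-(triisopropylsilyloxy)benzaldehyde
Conditions: i-Pr3SiCl, imidazole, DMF, 25 °C
Reagents that add atoms: chlorotriisopropylsilane, CC(C)[Si](Cl)(C(C)C)C(C)C
Why: Imidazole-promoted silylation of the phenol. The bulky aryl silyl ether is chosen to survive carbonate, hydride, alkyllithium and boron triflate in later steps.

Step 6
Reactants: 10 3-methoxy-4-(triisopropylsilyloxy)benzaldehyde
Product: 11 [3-methoxy-4-(triisopropylsilyloxy)phenyl]methanol
Conditions: NaBH4, MeOH, 0 °C
Reagents that add atoms: none
Why: Borohydride reduction of an aromatic aldehyde; the aryl silyl ether is inert at 0 °C.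

Step 7
Reactants: 11 [3-methoxy-4-(triisopropylsilyloxy)phenyl]methanol
Product: 12 4-(bromomethyl)-2-methoxy-1-(triisopropylsilyloxy)benzene
Conditions: CBr4, PPh3, CH2Cl2, 0 °C; used without chromatography
Reagents that add atoms: carbon tetrabromide, BrC(Br)(Br)Br
Why: Appel bromination under neutral conditions, which avoids the acid that would ionise the electron-rich benzylic position or cleave the silyl ether.

Step 8
Reactants: 12 4-(bromomethyl)-2-methoxy-1-(triisopropylsilyloxy)benzene; 8 (2S,5S)-2,5-dimethylthiolane
Product: 13 (2S,5S)-1-[3-methoxy-4-(triisopropylsilyloxy)benzyl]-2,5-dimethylthiolan-1-ium tetrafluoroborate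
Conditions: 8 (1.5 equiv), AgBF4 (1.05 equiv), CH2Cl2, 0 → 25 °C, dark
Reagents that add atoms: silver tetrafluoroborate, [Ag+].F[B-](F)(F)F
Why: S-Alkylation of the sulfide, made irreversible by precipitation of AgBr, with a non-nucleophilic counter-ion installed. Sulfur carries two identical (S)-configured ring carbons and is not a stereocentre, so a single salt results.

Step 9
Reactants: 5 4-bromo-2-[2-(tert-butyldimethylsilyloxy)-1-(4-methylphenylsulfonyl)ethyl]-6-methoxyphenol; 13 (2S,5S)-1-[3-methoxy-4-(triisopropylsilyloxy)benzyl]-2,5-dimethylthiolan-1-ium tetrafluoroborate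
Product: 17 (2S,3R)-5-bromo-3-[(tert-butyldimethylsilyloxy)methyl]-7-methoxy-2-[3-methoxy-4-(triisopropylsilyloxy)phenyl]-2,3-dihydro-1-benzofuran, via o-quinone methide 14 (not isolated), via sulfonium ylide 15 (not isolated), via betaine 16 (not isolated)
Conditions: 5 added over 1 h to 13 (1.3 equiv) and Cs2CO3 (3 equiv), CH2Cl2, −20 → 0 °C
Reagents that add atoms: none
Why: Proposed new method: Cs2CO3 deprotonates the phenol of 5, whose phenoxide expels p-toluenesulfinate to give the (E)-o-quinone methide 14, and removes a benzylic proton of 13 to give the semi-stabilised ylide 15. The ylide carbon adds to the exocyclic carbon of 14 (C2–C3), which rearomatises ring B and gives the phenoxide–sulfonium betaine 16; the phenoxide then displaces the thiolane at C2 with inversion in a 5-exo-tet SN2 closure (O1–C2), which forms the dihydrofuran ring and returns sulfide 8. The closest known reaction type is the carbonate-mediated [4+1] annulation of sulfonium ylides with o-quinone methides released from 2-(1-sulfonylalkyl)phenols, which gives trans-2,3-dihydrobenzofurans, taken together with asymmetric benzylidene transfer from 2,5-dimethylthiolanium ylides to aldehydes; new here is the chiral semi-stabilised benzylide on an o-quinone methide that bears an enolisable alkyl group. C2 is controlled by the C2-symmetric thiolanium ring: sulfur is not a stereocentre, the ylide has one preferred conformation, and the methyl group next to sulfur screens one face of the carbanion, so one configuration is fixed in the addition and inverted cleanly in the closure. C3 is controlled relative to C2: closure needs phenoxide and sulfonium antiperiplanar, and the betaine that reaches this geometry with ring A and the CH2OTBS arm on opposite sides closes fastest while the other can revert, so the ring should come out trans. The step needs addition to outrun the 1,5-hydrogen shift of 14 and O-benzylation of the phenoxide by 13; the E geometry of 14 holds the CH2 hydrogens away from the carbonyl oxygen, and slow addition of 5 to an excess of ylide at low temperature keeps the free o-quinone methide scarce. The aryl bromide, the silyl ethers and the methyl ethers are inert to carbonate.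

Step 10
Reactants: 17 (2S,3R)-5-bromo-3-[(tert-butyldimethylsilyloxy)methyl]-7-methoxy-2-[3-methoxy-4-(triisopropylsilyloxy)phenyl]-2,3-dihydro-1-benzofuran
Product: 19 (2S,3R)-3-[(tert-butyldimethylsilyloxy)methyl]-7-methoxy-2-[3-methoxy-4-(triisopropylsilyloxy)phenyl]-2,3-dihydro-1-benzofuran-5-carbaldehyde, via aryllithium 18 (not isolated)
Conditions: n-BuLi (1.1 equiv), THF, −78 °C; DMF, −78 → 0 °C; aq. NH4Cl
Reagents that add atoms: N,N-dimethylformamide, CN(C)C=O
Why: Bromine–lithium exchange at −78 °C is faster than deprotonation at C2 or C3, and the aryllithium is formylated by DMF (Bouveault-type formylation). Both stereocentres and all silyl ethers are untouched.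

Step 11
Reactants: 20 homovanillic acid [(4-hydroxy-3-methoxyphenyl)acetic acid]
Product: 22 [3-methoxy-4-(triisopropylsilyloxy)phenyl]acetic acid, via bis-silyl derivative 21 (not isolated)
Conditions: i-Pr3SiCl (2.3 equiv), imidazole, DMF, 25 °C; then AcOH/THF/H2O, 25 °C
Reagents that add atoms: chlorotriisopropylsilane, CC(C)[Si](Cl)(C(C)C)C(C)C
Why: Silylation of phenol and carboxylic acid, followed by selective hydrolysis of the silyl ester, which is far more labile than the aryl silyl ether.

Step 12
Reactants: 22 [3-methoxy-4-(triisopropylsilyloxy)phenyl]acetic acid; 23 (4S)-4-benzyl-1,3-oxazolidin-2-one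
Product: 25 (4S)-4-benzyl-3-{[3-methoxy-4-(triisopropylsilyloxy)phenyl]acetyl}-1,3-oxazolidin-2-one, via mixed pivalic anhydride 24 (not isolated)
Conditions: t-BuCOCl, Et3N, THF, −20 °C; then LiCl, 23, −20 → 25 °C
Reagents that add atoms: none
Why: N-Acylation of the oxazolidinone through the mixed pivalic anhydride with LiCl/Et3N activation. The oxazolidinone attacks the less hindered arylacetyl carbonyl, and no strong base is present that could enolise the acidic arylacetyl unit.

Step 13
Reactants: 25 (4S)-4-benzyl-3-{[3-methoxy-4-(triisopropylsilyloxy)phenyl]acetyl}-1,3-oxazolidin-2-one; 19 (2S,3R)-3-[(tert-butyldimethylsilyloxy)methyl]-7-methoxy-2-[3-methoxy-4-(triisopropylsilyloxy)phenyl]-2,3-dihydro-1-benzofuran-5-carbaldehyde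
Product: 27 (4S)-4-benzyl-3-[(2S,3S)-3-{(2S,3R)-3-[(tert-butyldimethylsilyloxy)methyl]-7-methoxy-2-[3-methoxy-4-(triisopropylsilyloxy)phenyl]-2,3-dihydro-1-benzofuran-5-yl}-3-hydroxy-2-[3-methoxy-4-(triisopropylsilyloxy)phenyl]propanoyl]-1,3-oxazolidin-2-one, via boron enolate 26 (not isolated)
Conditions: 25 (1.5 equiv), n-Bu2BOTf (1.65 equiv), i-Pr2NEt (1.9 equiv), CH2Cl2, −78 → 0 °C; 19, −78 → 0 °C; pH 7 buffer, MeOH, 30% H2O2, 0 °C
Reagents that add atoms: none
Why: Evans syn aldol. The (Z)-dibutylboron enolate 26 reacts through a Zimmerman–Traxler chair in which the aldehyde approaches the enolate face remote from the benzyl group with the carbonyl dipoles opposed. This should set C8' and C7' together as the (2S,3S) syn adduct, which corresponds to (7'S,8'R) in 29. The remote C2/C3 centres play no part, and any minor enantiomer of 19 would emerge as a separable diastereomer.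

Step 14
Reactants: 27 the (2S,3S) aldol adduct of step 13
Product: 28 (1S,2R)-1-{(2S,3R)-3-[(tert-butyldimethylsilyloxy)methyl]-7-methoxy-2-[3-methoxy-4-(triisopropylsilyloxy)phenyl]-2,3-dihydro-1-benzofuran-5-yl}-2-[3-methoxy-4-(triisopropylsilyloxy)phenyl]propane-1,3-diol
Conditions: LiBH4 (2 equiv), H2O (2 equiv), THF/Et2O, 0 °C
Reagents that add atoms: none
Why: Reductive cleavage of the N-acyl oxazolidinone: hydride attacks the exocyclic carbonyl and the released aldehyde is reduced to C9'H2OH, with the auxiliary 23 recovered. The conditions at 0 °C are mild enough that the α-aryl centre should not epimerise.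

Step 15
Reactants: 28 the tris-silylated 1,3-diol of step 14
Product: 29 (1S,2R)-2-(4-hydroxy-3-methoxyphenyl)-1-[(2S,3R)-2-(4-hydroxy-3-methoxyphenyl)-3-(hydroxymethyl)-7-methoxy-2,3-dihydro-1-benzofuran-5-yl]propane-1,3-diol
Conditions: Bu4NF (4 equiv), AcOH (4 equiv), THF, 0 → 25 °C
Reagents that add atoms: none
Why: Fluoride cleavage of the two aryl silyl ethers and the primary silyl ether. Acetic acid protonates the phenoxides as they form, which prevents para-quinone methide opening of the O1–C2 bond from ring A and base-induced fragmentation of the 1,3-diol.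

## Compound list

1 | 4-bromo-2-methoxyphenol | COc1cc(Br)ccc1O | starting material
2 | (tert-butyldimethylsilyloxy)acetaldehyde | O=CCO[Si](C)(C)C(C)(C)C | starting material
3 | bromomagnesium 4-bromo-2-methoxyphenoxide (formed in the flask) | COc1cc(Br)ccc1O[Mg]Br | intermediate
4 | 4-bromo-2-[2-(tert-butyldimethylsilyloxy)-1-hydroxyethyl]-6-methoxyphenol, racemic | COc1cc(Br)cc(C(O)CO[Si](C)(C)C(C)(C)C)c1O | intermediate
5 | 4-bromo-2-[2-(tert-butyldimethylsilyloxy)-1-(4-methylphenylsulfonyl)ethyl]-6-methoxyphenol, racemic | COc1cc(Br)cc(C(CO[Si](C)(C)C(C)(C)C)S(=O)(=O)c2ccc(C)cc2)c1O | intermediate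
6 | (2R,5R)-hexane-2,5-diol | C[C@@H](O)CC[C@@H](C)O | starting material
7 | (2R,5R)-hexane-2,5-diyl dimethanesulfonate | C[C@@H](OS(C)(=O)=O)CC[C@@H](C)OS(C)(=O)=O | intermediate
8 | (2S,5S)-2,5-dimethylthiolane | C[C@H]1CC[C@H](C)S1 | intermediate
9 | vanillin | COc1cc(C=O)ccc1O | starting material
10 | 3-methoxy-4-(triisopropylsilyloxy)benzaldehyde | COc1cc(C=O)ccc1O[Si](C(C)C)(C(C)C)C(C)C | intermediate
11 | [3-methoxy-4-(triisopropylsilyloxy)phenyl]methanol | COc1cc(CO)ccc1O[Si](C(C)C)(C(C)C)C(C)C | intermediate
12 | 4-(bromomethyl)-2-methoxy-1-(triisopropylsilyloxy)benzene | COc1cc(CBr)ccc1O[Si](C(C)C)(C(C)C)C(C)C | intermediate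
13 | (2S,5S)-1-[3-methoxy-4-(triisopropylsilyloxy)benzyl]-2,5-dimethylthiolan-1-ium tetrafluoroborate | COc1cc(C[S+]2[C@@H](C)CC[C@@H]2C)ccc1O[Si](C(C)C)(C(C)C)C(C)C.F[B-](F)(F)F | intermediate
14 | (6E)-4-bromo-6-[2-(tert-butyldimethylsilyloxy)ethylidene]-2-methoxycyclohexa-2,4-dien-1-one (o-quinone methide, formed in the flask) | COC1=CC(Br)=C/C(=C\CO[Si](C)(C)C(C)(C)C)C1=O | intermediate
15 | (2S,5S)-2,5-dimethylthiolan-1-ium [3-methoxy-4-(triisopropylsilyloxy)phenyl]methylide (formed in the flask) | COc1cc([CH-][S+]2[C@@H](C)CC[C@@H]2C)ccc1O[Si](C(C)C)(C(C)C)C(C)C | intermediate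
16 | betaine: 4-bromo-2-{(1R,2R)-3-(tert-butyldimethylsilyloxy)-1-[(2S,5S)-2,5-dimethylthiolan-1-ium-1-yl]-1-[3-methoxy-4-(triisopropylsilyloxy)phenyl]propan-2-yl}-6-methoxyphenolate (formed in the flask) | COc1cc(Br)cc([C@H](CO[Si](C)(C)C(C)(C)C)[C@H](c2ccc(O[Si](C(C)C)(C(C)C)C(C)C)c(OC)c2)[S+]2[C@@H](C)CC[C@@H]2C)c1[O-] | intermediate
17 | (2S,3R)-5-bromo-3-[(tert-butyldimethylsilyloxy)methyl]-7-methoxy-2-[3-methoxy-4-(triisopropylsilyloxy)phenyl]-2,3-dihydro-1-benzofuran | COc1cc([C@H]2Oc3c(OC)cc(Br)cc3[C@@H]2CO[Si](C)(C)C(C)(C)C)ccc1O[Si](C(C)C)(C(C)C)C(C)C | intermediate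
18 | the 5-lithio derivative of 17, (2S,3R) (formed in the flask) | COc1cc([C@H]2Oc3c(OC)cc([Li])cc3[C@@H]2CO[Si](C)(C)C(C)(C)C)ccc1O[Si](C(C)C)(C(C)C)C(C)C | intermediate
19 | (2S,3R)-3-[(tert-butyldimethylsilyloxy)methyl]-7-methoxy-2-[3-methoxy-4-(triisopropylsilyloxy)phenyl]-2,3-dihydro-1-benzofuran-5-carbaldehyde | COc1cc([C@H]2Oc3c(OC)cc(C=O)cc3[C@@H]2CO[Si](C)(C)C(C)(C)C)ccc1O[Si](C(C)C)(C(C)C)C(C)C | intermediate
20 | homovanillic acid, (4-hydroxy-3-methoxyphenyl)acetic acid | COc1cc(CC(=O)O)ccc1O | starting material
21 | triisopropylsilyl [3-methoxy-4-(triisopropylsilyloxy)phenyl]acetate (formed in the flask) | COc1cc(CC(=O)O[Si](C(C)C)(C(C)C)C(C)C)ccc1O[Si](C(C)C)(C(C)C)C(C)C | intermediate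
22 | [3-methoxy-4-(triisopropylsilyloxy)phenyl]acetic acid | COc1cc(CC(=O)O)ccc1O[Si](C(C)C)(C(C)C)C(C)C | intermediate
23 | (4S)-4-benzyl-1,3-oxazolidin-2-one | O=C1N[C@@H](Cc2ccccc2)CO1 | starting material
24 | [3-methoxy-4-(triisopropylsilyloxy)phenyl]acetic pivalic anhydride (formed in the flask) | COc1cc(CC(=O)OC(=O)C(C)(C)C)ccc1O[Si](C(C)C)(C(C)C)C(C)C | intermediate
25 | (4S)-4-benzyl-3-{[3-methoxy-4-(triisopropylsilyloxy)phenyl]acetyl}-1,3-oxazolidin-2-one | COc1cc(CC(=O)N2[C@@H](Cc3ccccc3)COC2=O)ccc1O[Si](C(C)C)(C(C)C)C(C)C | intermediate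
26 | (Z)-dibutylboron enolate of 25 (formed in the flask) | COc1cc(/C=C(\OB(CCCC)CCCC)N2[C@@H](Cc3ccccc3)COC2=O)ccc1O[Si](C(C)C)(C(C)C)C(C)C | intermediate
27 | (4S)-4-benzyl-3-[(2S,3S)-3-{(2S,3R)-3-[(tert-butyldimethylsilyloxy)methyl]-7-methoxy-2-[3-methoxy-4-(triisopropylsilyloxy)phenyl]-2,3-dihydro-1-benzofuran-5-yl}-3-hydroxy-2-[3-methoxy-4-(triisopropylsilyloxy)phenyl]propanoyl]-1,3-oxazolidin-2-one | COc1cc([C@H]2Oc3c(OC)cc([C@@H](O)[C@@H](C(=O)N4[C@@H](Cc5ccccc5)COC4=O)c4ccc(O[Si](C(C)C)(C(C)C)C(C)C)c(OC)c4)cc3[C@@H]2CO[Si](C)(C)C(C)(C)C)ccc1O[Si](C(C)C)(C(C)C)C(C)C | intermediate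
28 | (1S,2R)-1-{(2S,3R)-3-[(tert-butyldimethylsilyloxy)methyl]-7-methoxy-2-[3-methoxy-4-(triisopropylsilyloxy)phenyl]-2,3-dihydro-1-benzofuran-5-yl}-2-[3-methoxy-4-(triisopropylsilyloxy)phenyl]propane-1,3-diol | COc1cc([C@H]2Oc3c(OC)cc([C@@H](O)[C@@H](CO)c4ccc(O[Si](C(C)C)(C(C)C)C(C)C)c(OC)c4)cc3[C@@H]2CO[Si](C)(C)C(C)(C)C)ccc1O[Si](C(C)C)(C(C)C)C(C)C | intermediate
29 | (1S,2R)-2-(4-hydroxy-3-methoxyphenyl)-1-[(2S,3R)-2-(4-hydroxy-3-methoxyphenyl)-3-(hydroxymethyl)-7-methoxy-2,3-dihydro-1-benzofuran-5-yl]propane-1,3-diol | COc1cc([C@H]2Oc3c(OC)cc([C@@H](O)[C@@H](CO)c4ccc(O)c(OC)c4)cc3[C@@H]2CO)ccc1O | target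

## Step count and risks

Total: 15 steps. Longest linear sequence: 9 steps (vanillin **9** → **10** → **11** → **12** → **13** → **17** → **19** → **27** → **28** → **29**; steps 5–10 and 13–15).

**Step 9 (key step, proposed new method).** The most likely failure is insufficient facial discrimination by the thiolanium ylide. The sulfide has only been shown to control addition to a carbonyl group, and in a conjugate addition with a possibly reversible betaine the selection may be made at a different stage. Loss of material through tautomerisation of the quinone methide or O-benzylation of the phenoxide is the second concern. Fallback, from **12** and **5**, returning at **17**: alkylation of tetrahydrothiophene with **12** (AgBF4, CH2Cl2) would give the achiral 1-[3-methoxy-4-(triisopropylsilyloxy)benzyl]thiolan-1-ium tetrafluoroborate F1. With Cs2CO3 in the presence of **5**, its ylide, thiolan-1-ium [3-methoxy-4-(triisopropylsilyloxy)phenyl]methylide F2, would undergo the established racemic [4+1] annulation of sulfonium ylides with sulfone-derived o-quinone methides. This gives the trans product as the racemate of **17** and its mirror image, (2R,3S)-5-bromo-3-[(tert-butyldimethylsilyloxy)methyl]-7-methoxy-2-[3-methoxy-4-(triisopropylsilyloxy)phenyl]-2,3-dihydro-1-benzofuran F3. Preparative chromatography on a polysaccharide chiral stationary phase would then deliver **17**. The source of absolute configuration changes from reagent control to resolution, at the cost of half the material.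

**Step 1.** The magnesium phenoxide is deactivated by the para bromine, so carbon–carbon bond formation may be slow and the enolisable aldehyde may self-condense first. Fallback, from **1**, returning at **4**: ortho-formylation of **1** (MgCl2, Et3N, paraformaldehyde, MeCN, reflux) would give 5-bromo-2-hydroxy-3-methoxybenzaldehyde F4, which is also an article of commerce. Wittig methylenation (Ph3P=CH2 in excess, THF) would give 4-bromo-2-ethenyl-6-methoxyphenol F5. Upjohn dihydroxylation (catalytic OsO4, N-methylmorpholine N-oxide) would give 1-(5-bromo-2-hydroxy-3-methoxyphenyl)ethane-1,2-diol F6. Silylation of the primary hydroxyl and the phenol (t-BuMe2SiCl 2.2 equiv, imidazole, CH2Cl2, 0 °C) would give 1-[5-bromo-2-(tert-butyldimethylsilyloxy)-3-methoxyphenyl]-2-(tert-butyldimethylsilyloxy)ethanol F7, whose aryl silyl ether alone is cleaved by K2CO3 in MeOH to give **4**.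

**Step 2.** The protic acid may remove the primary silyl ether, or the benzylic cation may lose a proton towards the enol ether, before sulfinate capture; the ring is not strongly donating and the adjacent oxygenated carbon slows ionisation. Fallback, from **4**, returning at **5**: ZnI2-mediated substitution of the benzylic hydroxyl by the more nucleophilic 4-methylbenzenethiol (CH2Cl2, 25 °C) would give 4-bromo-2-[2-(tert-butyldimethylsilyloxy)-1-(4-methylphenylsulfanyl)ethyl]-6-methoxyphenol F8, and oxidation at sulfur (m-chloroperbenzoic acid 2.2 equiv, CH2Cl2, 0 °C) would give **5**.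

**Step 14.** The lithium aldolate of an α-aryl β-hydroxy imide can undergo retro-aldol cleavage or epimerise at C8' before hydride is delivered, because the arylacetyl enolate is a good leaving group. Fallback, from **27**, returning at **29**: silylation of the C7' hydroxyl (t-BuMe2SiOTf, 2,6-lutidine, CH2Cl2, −78 °C) would give (4S)-4-benzyl-3-[(2S,3S)-3-(tert-butyldimethylsilyloxy)-3-{(2S,3R)-3-[(tert-butyldimethylsilyloxy)methyl]-7-methoxy-2-[3-methoxy-4-(triisopropylsilyloxy)phenyl]-2,3-dihydro-1-benzofuran-5-yl}-2-[3-methoxy-4-(triisopropylsilyloxy)phenyl]propanoyl]-1,3-oxazolidin-2-one F9, which cannot undergo retro-aldol cleavage. LiBH4 reduction would then give (2R,3S)-3-(tert-butyldimethylsilyloxy)-3-{(2S,3R)-3-[(tert-butyldimethylsilyloxy)methyl]-7-methoxy-2-[3-methoxy-4-(triisopropylsilyloxy)phenyl]-2,3-dihydro-1-benzofuran-5-yl}-2-[3-methoxy-4-(triisopropylsilyloxy)phenyl]propan-1-ol F10, and the buffered fluoride conditions of step 15 would remove all four silyl groups to give **29**.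

## Further compounds

F1 | step 9 | 1-[3-methoxy-4-(triisopropylsilyloxy)benzyl]thiolan-1-ium tetrafluoroborate | COc1cc(C[S+]2CCCC2)ccc1O[Si](C(C)C)(C(C)C)C(C)C.F[B-](F)(F)F
F2 | step 9 | thiolan-1-ium [3-methoxy-4-(triisopropylsilyloxy)phenyl]methylide | COc1cc([CH-][S+]2CCCC2)ccc1O[Si](C(C)C)(C(C)C)C(C)C
F3 | step 9 | (2R,3S)-5-bromo-3-[(tert-butyldimethylsilyloxy)methyl]-7-methoxy-2-[3-methoxy-4-(triisopropylsilyloxy)phenyl]-2,3-dihydro-1-benzofuran | COc1cc([C@@H]2Oc3c(OC)cc(Br)cc3[C@H]2CO[Si](C)(C)C(C)(C)C)ccc1O[Si](C(C)C)(C(C)C)C(C)C
F4 | step 1 | 5-bromo-2-hydroxy-3-methoxybenzaldehyde | COc1cc(Br)cc(C=O)c1O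
F5 | step 1 | 4-bromo-2-ethenyl-6-methoxyphenol | COc1cc(Br)cc(C=C)c1O
F6 | step 1 | 1-(5-bromo-2-hydroxy-3-methoxyphenyl)ethane-1,2-diol, racemic | COc1cc(Br)cc(C(O)CO)c1O
F7 | step 1 | 1-[5-bromo-2-(tert-butyldimethylsilyloxy)-3-methoxyphenyl]-2-(tert-butyldimethylsilyloxy)ethanol, racemic | COc1cc(Br)cc(C(O)CO[Si](C)(C)C(C)(C)C)c1O[Si](C)(C)C(C)(C)C
F8 | step 2 | 4-bromo-2-[2-(tert-butyldimethylsilyloxy)-1-(4-methylphenylsulfanyl)ethyl]-6-methoxyphenol, racemic | COc1cc(Br)cc(C(CO[Si](C)(C)C(C)(C)C)Sc2ccc(C)cc2)c1O
F9 | step 14 | (4S)-4-benzyl-3-[(2S,3S)-3-(tert-butyldimethylsilyloxy)-3-{(2S,3R)-3-[(tert-butyldimethylsilyloxy)methyl]-7-methoxy-2-[3-methoxy-4-(triisopropylsilyloxy)phenyl]-2,3-dihydro-1-benzofuran-5-yl}-2-[3-methoxy-4-(triisopropylsilyloxy)phenyl]propanoyl]-1,3-oxazolidin-2-one | COc1cc([C@H]2Oc3c(OC)cc([C@@H](O[Si](C)(C)C(C)(C)C)[C@@H](C(=O)N4[C@@H](Cc5ccccc5)COC4=O)c4ccc(O[Si](C(C)C)(C(C)C)C(C)C)c(OC)c4)cc3[C@@H]2CO[Si](C)(C)C(C)(C)C)ccc1O[Si](C(C)C)(C(C)C)C(C)C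
F10 | step 14 | (2R,3S)-3-(tert-butyldimethylsilyloxy)-3-{(2S,3R)-3-[(tert-butyldimethylsilyloxy)methyl]-7-methoxy-2-[3-methoxy-4-(triisopropylsilyloxy)phenyl]-2,3-dihydro-1-benzofuran-5-yl}-2-[3-methoxy-4-(triisopropylsilyloxy)phenyl]propan-1-ol | COc1cc([C@H]2Oc3c(OC)cc([C@@H](O[Si](C)(C)C(C)(C)C)[C@@H](CO)c4ccc(O[Si](C(C)C)(C(C)C)C(C)C)c(OC)c4)cc3[C@@H]2CO[Si](C)(C)C(C)(C)C)ccc1O[Si](C(C)C)(C(C)C)C(C)C
A1 | alternative 1 | [(2S,3R)-5-(1,3-dioxolan-2-yl)-7-methoxy-2-[3-methoxy-4-(triisopropylsilyloxy)phenyl]-2,3-dihydro-1-benzofuran-3-yl]methanol | COc1cc([C@H]2Oc3c(OC)cc(C4OCCO4)cc3[C@@H]2CO)ccc1O[Si](C(C)C)(C(C)C)C(C)C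
A2 | alternative 1 | (2S)-2-{(R)-[2-bromo-4-(1,3-dioxolan-2-yl)-6-methoxyphenoxy][3-methoxy-4-(triisopropylsilyloxy)phenyl]methyl}oxirane | COc1cc([C@@H](Oc2c(Br)cc(C3OCCO3)cc2OC)[C@@H]2CO2)ccc1O[Si](C(C)C)(C(C)C)C(C)C
A3 | alternative 2 | methyl (2S,3S)-5-bromo-7-methoxy-2-[3-methoxy-4-(triisopropylsilyloxy)phenyl]-2,3-dihydro-1-benzofuran-3-carboxylate (trans) | COc1cc([C@H]2Oc3c(OC)cc(Br)cc3[C@@H]2C(=O)OC)ccc1O[Si](C(C)C)(C(C)C)C(C)C
A4 | alternative 2 | methyl 2-(5-bromo-3-methoxy-2-{[3-methoxy-4-(triisopropylsilyloxy)phenyl]methoxy}phenyl)-2-diazoacetate | COC(=O)C(=[N+]=[N-])c1cc(Br)cc(OC)c1OCc1ccc(O[Si](C(C)C)(C(C)C)C(C)C)c(OC)c1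
A5 | alternative 2 | methyl (2S,3R)-5-bromo-7-methoxy-2-[3-methoxy-4-(triisopropylsilyloxy)phenyl]-2,3-dihydro-1-benzofuran-3-carboxylate (cis) | COc1cc([C@H]2Oc3c(OC)cc(Br)cc3[C@H]2C(=O)OC)ccc1O[Si](C(C)C)(C(C)C)C(C)C
A6 | alternative 3 | [(2S,3R)-5-bromo-7-methoxy-2-[3-methoxy-4-(triisopropylsilyloxy)phenyl]-2,3-dihydro-1-benzofuran-3-yl]methanol | COc1cc([C@H]2Oc3c(OC)cc(Br)cc3[C@@H]2CO)ccc1O[Si](C(C)C)(C(C)C)C(C)C
A7 | alternative 3 | (2R)-2-(5-bromo-2-hydroxy-3-methoxyphenyl)-1-[3-methoxy-4-(triisopropylsilyloxy)phenyl]propane-1,3-diol, either C1 epimer | COc1cc(C(O)[C@@H](CO)c2cc(Br)cc(OC)c2O)ccc1O[Si](C(C)C)(C(C)C)C(C)C
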